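The runs come from a simulation on assumed constants, noise included.

Teal and grey, the two earlier runs, differed in c(substrate) at the same equivalents of partner and rival reagent, so c(partner) and c(rival reagent) differed with it, and I read one run against the other.

all flasks: rival reagent 1.05 equiv

| charge | substrate | partner | remark | time |
|---|---|---|---|---|
| teal | 0.32 mM | 1.5 equiv | run made earlier |  |
| grey | 7.1 mM | 1.5 equiv | run made earlier |  |
| epsilon | 0.60 mM | 1.50 equiv |  | 15 min |
| gamma | 8.0 mM | 1.50 equiv |  | 15 min |
| theta | 1.2 mM | 1.50 equiv |  | 15 min |
| alpha | 2.0 mM | 1.50 equiv |  | 15 min |

| run | time / min | target / % | side product / % | isomer of the product / % |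
|---|---|---|---|---|
| teal | 2.00 | 75 | 16 | 16 |
| teal | 4.00 | 61 | 12 | 25 |
| teal | 5.00 | 55 | 13 | 30 |
| teal | 8.00 | 44 | 12 | 44 |
| teal | 10.0 | 34 | 9 | 47 |
| grey | 2.00 | 54 | 13 | 13 |
| grey | 4.00 | 31 | 7 | 17 |
| grey | 5.00 | 25 | 13 | 22 |
| grey | 8.00 | 12 | 16 | 27 |
| grey | 10.0 | 10 | 10 | 33 |

(each reading ± 2 percentage points)

- what may be going on: rival reagent + target -> over-reaction product; substrate + rival reagent -> side product; target <-> isomer of the product; substrate + partner -> target

* all flasks from highest to lowest share of target in all that became target or side product or isomer of the product or over-reaction product, at 15 min (epsilon / gamma / theta / alpha)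
* the share of target in all that became target or side product or isomer of the product or over-reaction product of the flask you put first, at 15 min
* the share of target in all that became target or side product or isomer of the product or over-reaction product of the flask you put last, at 15 min

In teal the three columns already summed to 107% of the charge at 2.00 min. I took the substrate as used up by then, which makes the share asked simply the target yield. The side product in teal read 12% at 8.00 min, so I let 88.0% of the charge enter as target.

Then I worked with the fraction of target left, as for any decay. From 2.00 min to 10.0 min teal kept 45.3% and grey 18.5%. As time constants these readings give loss rates of 0.0989 /min and 0.211 /min, grey's being twice teal's.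

Dividing that gap by the gap in c(substrate) gave the extra loss rate of target per mM of substrate charged, 0.0165 /mM/min, on top of a base of 0.0936 /min. This treats the loss as pseudo-first-order, as if the rival reagent held still.

Target left is then the entering share times exp(−rate × time). My reckoning ranked the flasks by c(substrate), with epsilon lowest and first at 18.6%, and gamma last at 2.98%.

The forecast gave epsilon > theta > alpha > gamma, with 22% (17% to 27%) and 5% (2% to 8%), on the ground that “Over-reaction therefore grows with concentration”. My two figures stood lower than its values.

The flasks came out as epsilon > theta > alpha > gamma, with epsilon at 20.3% and gamma at 4.69%.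

    rival reagent + target → over-reaction product (k = 0.500 /M/s)
    substrate + rival reagent → side product (k = 18.0 /M/s)
    target ⇌ isomer of the product (K = 8.90, k = 0.00160 /s)
    substrate + partner → target (k = 130 /M/s)

The extra loss rate put 0.132 /min on gamma and 0.00990 /min on epsilon, and at 15.0 min epsilon held 10.4% over-reaction product against 53.1% in gamma. For gamma read at 10 min, the base plus this extra rate gave 9.21% target, and that neighbour flask held 9.72%.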